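## Retrosynthetic overview

- Only the central pyrrole has to be built, since both indoles are bought. N1–C5 with the acetyl group is an aminoacetone unit. C2 (CO2Me)–C3 (indolyl)–C4 (indolyl) is the carbon chain of a 3,4-bis(indol-3-yl)-2-oxobut-3-enoate.
- Cutting N1–C2 (ketimine) and C4–C5 (1,5-electrocyclization of a 2-azapentadienyl anion, then dehydrogenation) leads back to these two partners.
- The enone is cut at C3=C4 (Knoevenagel condensation) into methyl indole-3-pyruvate and 1-Boc-indole-3-carboxaldehyde. Only the indole on C4 is conjugated with the keto group, so only that indole needs the Boc group.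
- Order: esterification and N-Boc protection, then C3=C4, then the pyrrole ring (N1–C2, C4–C5, aromatisation) in one flask, then thermal loss of Boc.

Key step: step 4

Remark: Boc = tert-butoxycarbonyl. Compound 2 is drawn as its keto tautomer although it should exist largely as the enol. Intermediates 5 and 9 are racemic diastereomer mixtures whose sp3 centres all disappear before 10.

## Route

Step 1
Reactants: 1 indole-3-pyruvic acid
Product: 2 methyl 3-(1H-indol-3-yl)-2-oxopropanoate (methyl indole-3-pyruvate)
Conditions: KHCO3 (1.1 equiv), MeI (1.5 equiv), DMF, 0 °C to rt, argon, dark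
Reagents that add atoms: iodomethane, CI
Why: Carboxylate O-alkylation (SN2 esterification): bicarbonate ionises only the alpha-keto acid, not the enol or the indole N–H, so that iodomethane should methylate the carboxylate alone under acid-free conditions that spare the sensitive indolylpyruvate.

Step 2
Reactants: 3 1H-indole-3-carboxaldehyde
Product: 4 tert-butyl 3-formyl-1H-indole-1-carboxylate (1-Boc-indole-3-carboxaldehyde)
Conditions: Boc2O (1.1 equiv), DMAP (5 mol %), MeCN, rt
Reagents that add atoms: di-tert-butyl dicarbonate, CC(C)(C)OC(=O)OC(=O)OC(C)(C)C
Why: DMAP-catalysed N-tert-butoxycarbonylation: the N–H of this vinylogous formamide is acidic enough to be acylated cleanly at room temperature, and the carbamate restores normal aldehyde electrophilicity for step 3.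

Step 3
Reactants: 2 methyl indole-3-pyruvate; 4 1-Boc-indole-3-carboxaldehyde (1.1 equiv)
Product: 6 methyl (E)-4-(1-Boc-indol-3-yl)-3-(1H-indol-3-yl)-2-oxobut-3-enoate, via Mannich base 5 (not isolated)
Conditions: piperidine (0.2 equiv), AcOH (0.2 equiv), 4 Å MS, toluene, 80 °C, slow addition of 2
Reagents that add atoms: none
Why: Knoevenagel condensation: the doubly activated C3 methylene of 2 attacks the piperidinium ion of 4 to give the beta-amino ketone 5, which, unlike an aldol adduct, has no gamma-oxygen that could lactonise onto the methyl ester and which loses piperidine by E1cB, while removal of water drives the equilibrium; the sp3 centres of 5 vanish and the E alkene (indoles cis, keto ester away from the Boc-indole) should prevail on steric grounds.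

Step 4
Reactants: 6 methyl (E)-4-(1-Boc-indol-3-yl)-3-(1H-indol-3-yl)-2-oxobut-3-enoate; 7 aminoacetone hydrochloride
Product: 10 methyl 5-acetyl-4-(1-Boc-indol-3-yl)-3-(1H-indol-3-yl)-1H-pyrrole-2-carboxylate, via ketimine 8 (not isolated), via dihydropyrrole 9 (not isolated)
Conditions: 7 (2 equiv, four portions), pyridine, 4 Å MS, 90 °C, N2; then Cu(OAc)2 (20 mol %), air, 60 °C
Reagents that add atoms: none
Why: Proposed new method: pyridine frees only a small stationary amount of aminoacetone from 7, which adds 1,2 to the ester-activated keto group of 6, and the sieves take up the water to give the 1-azadiene 8 (N1–C2). The CH2 of 8 sits between the acetyl group and the imine nitrogen, so that mild base (or a 1,2-proton shift to the N–H azomethine ylide) turns C5–N1–C2–C3–C4 into a five-atom, six-electron 2-azapentadienyl system, which closes the pyrrole ring thermally by disrotatory 1,5-electrocyclization (C4–C5), a pericyclic mode that does not suffer the geometric handicap of a 5-endo-trig Michael addition. The 1-azaallyl anion N1–C2–C3 left by the closure carries its ester on the central carbon and gains little from it, so the closure is expected to be reversible until protonation gives the dehydroamino ester 9 and Cu(OAc)2 with air (divalent copper as electron-transfer catalyst, O2 as terminal oxidant) removes H-4 and H-5 to give the aromatic 10, which drains all equilibria, including the 1,3-proton shift of 8 to its transaminated isomer. The closest known reaction type is the one-pot condensation of chalcone-type enones with glycine ester or glycine amide hydrochlorides in hot pyridine, 1,5-electrocyclization and copper-mediated dehydrogenation to pyrrole-2-carboxylic acid derivatives; the alpha-amino ketone as amine partner and the alpha-keto ester as enone partner are the untested elements. C4 and C5 of 9 are the only new stereocentres (cis by disrotation of the two outward groups, C5 epimerisable), they need no control because both become sp2 in 10, and the E geometry of 6 merely keeps the Boc-indole turned outward and so out of reach of a competing 1,7-closure. The step needs 1,2- over 1,4-addition and over ester aminolysis, secured by the trisubstituted donor-bearing alkene terminus and by the faster ketimine formation driven by water removal, cross- over self-condensation of aminoacetone, secured by keeping it largely protonated and adding it in portions, and a C4 terminus that still accepts a bond, secured by the N-Boc group, which curbs the vinylogous-amide donation of that indole.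

Step 5
Reactants: 10 methyl 5-acetyl-4-(1-Boc-indol-3-yl)-3-(1H-indol-3-yl)-1H-pyrrole-2-carboxylate
Product: 11 methyl 5-acetyl-3,4-di(1H-indol-3-yl)-1H-pyrrole-2-carboxylate (target)
Conditions: neat, 180 °C, 1 mbar, 30 min, dark
Reagents that add atoms: none
Why: Thermolytic Boc cleavage: the indole carbamate fragments in a retro-ene manner to isobutene and the N-carboxylic acid, which loses CO2, and since no acid, base or nucleophile is present the methyl ester, the acetyl group and the acid-sensitive indoles should remain untouched.

## Compound list

1 | indole-3-pyruvic acid, 3-(1H-indol-3-yl)-2-oxopropanoic acid | O=C(O)C(=O)Cc1c[nH]c2ccccc12 | starting material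
2 | methyl 3-(1H-indol-3-yl)-2-oxopropanoate | COC(=O)C(=O)Cc1c[nH]c2ccccc12 | intermediate
3 | 1H-indole-3-carboxaldehyde | O=Cc1c[nH]c2ccccc12 | starting material
4 | tert-butyl 3-formyl-1H-indole-1-carboxylate | CC(C)(C)OC(=O)n1cc(C=O)c2ccccc12 | intermediate
5 | methyl 4-(1-Boc-indol-3-yl)-3-(1H-indol-3-yl)-2-oxo-4-(piperidin-1-yl)butanoate (racemic diastereomer mixture, not isolated) | COC(=O)C(=O)C(c1c[nH]c2ccccc12)C(N1CCCCC1)c1cn(C(=O)OC(C)(C)C)c2ccccc12 | intermediate
6 | methyl (E)-4-(1-Boc-indol-3-yl)-3-(1H-indol-3-yl)-2-oxobut-3-enoate | COC(=O)C(=O)/C(c1c[nH]c2ccccc12)=C/c1cn(C(=O)OC(C)(C)C)c2ccccc12 | intermediate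
7 | aminoacetone hydrochloride, 1-aminopropan-2-one hydrochloride | CC(=O)CN.Cl | starting material
8 | methyl (3E)-4-(1-Boc-indol-3-yl)-3-(1H-indol-3-yl)-2-[(2-oxopropyl)imino]but-3-enoate (C=N geometry not defined, not isolated) | COC(=O)C(=NCC(C)=O)/C(c1c[nH]c2ccccc12)=C/c1cn(C(=O)OC(C)(C)C)c2ccccc12 | intermediate
9 | methyl 5-acetyl-4-(1-Boc-indol-3-yl)-3-(1H-indol-3-yl)-4,5-dihydro-1H-pyrrole-2-carboxylate (racemic, C4/C5 configuration not defined, in equilibrium with its 1-pyrroline tautomer, not isolated) | COC(=O)C1=C(c2c[nH]c3ccccc23)C(c2cn(C(=O)OC(C)(C)C)c3ccccc23)C(C(C)=O)N1 | intermediate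
10 | methyl 5-acetyl-4-(1-Boc-indol-3-yl)-3-(1H-indol-3-yl)-1H-pyrrole-2-carboxylate | COC(=O)c1[nH]c(C(C)=O)c(-c2cn(C(=O)OC(C)(C)C)c3ccccc23)c1-c1c[nH]c2ccccc12 | intermediate
11 | methyl 5-acetyl-3,4-di(1H-indol-3-yl)-1H-pyrrole-2-carboxylate | COC(=O)c1[nH]c(C(C)=O)c(-c2c[nH]c3ccccc23)c1-c1c[nH]c2ccccc12 | target

## Step count

Total step count: 5.
Longest linear sequence: 4 steps (1 → 2 → 6 → 10 → 11, or 3 → 4 → 6 → 10 → 11).

## Steps most likely to fail

**Step 4 (the labelled step).**
Several processes could defeat it:
- Aminoacetone may dimerise to the dihydropyrazine faster than it meets the hindered ketone.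
- The amine may attack the activated methyl ester.
- The open anion, stabilised by two acceptors, may stay open.
- The Boc group may be lost before closure, which would deactivate C4.

The fallback uses known chemistry, sets out from 6 and takes an amine from the established scope that cannot self-condense. Compound 6 is heated with commercial 2-amino-N-methoxy-N-methylacetamide hydrochloride in pyridine over 4 Å MS and then oxidised with Cu(OAc)2 and air. This is the known glycine amide variant of the electrocyclization and oxidation sequence. It should give the Weinreb amide methyl 4-(1-Boc-indol-3-yl)-3-(1H-indol-3-yl)-5-[methoxy(methyl)carbamoyl]-1H-pyrrole-2-carboxylate F1. Weinreb ketone synthesis follows with MeMgBr (3.5 equiv, two of them consumed by the N–H groups, THF, −40 to 0 °C). It should convert the chelating amide faster than the ester of the magnesiated pyrrole, and it comes back to the route at 10.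

**Step 3.**
Three processes could interfere:
- The enolate of 2 may add to the free aldehyde instead of its iminium ion, and the gamma-alkoxide may then lactonise onto the methyl ester (isotetronic acid formation).
- Compound 2 may undergo self-aldolisation.
- The Boc group may be transferred to piperidine.

The fallback gives up the condensation of 2 and makes the C3–indole bond by cross-coupling. It sets out from 4.
- Wittig reaction with methyl 2-oxo-3-(triphenylphosphoranylidene)propanoate (toluene, 80 °C) should give methyl (E)-4-(1-Boc-indol-3-yl)-2-oxobut-3-enoate F2.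
- Br2 (CH2Cl2, −78 to 0 °C) should add to the alkene to give methyl 3,4-dibromo-4-(1-Boc-indol-3-yl)-2-oxobutanoate F3.
- Et3N removes HBr from the dibromide in the same flask to give methyl (Z)-3-bromo-4-(1-Boc-indol-3-yl)-2-oxobut-3-enoate F4.
- Suzuki–Miyaura coupling of the bromide with commercial 3-(4,4,5,5-tetramethyl-1,3,2-dioxaborolan-2-yl)-1H-indole (Pd(PPh3)4, K3PO4, dioxane, 80 °C) should proceed with retention at the alkene and comes back to the route at 6.

**Step 1.**
Acid 1 and ester 2 are sensitive to air and base. Oxidative cleavage of the enol, self-aldolisation, or methylation at the enol oxygen or at C3 may erode the material.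

The fallback avoids 1 altogether and sets out from 4. Horner–Wadsworth–Emmons olefination with commercial methyl 2-[(tert-butoxycarbonyl)amino]-2-(dimethoxyphosphoryl)acetate (DBU, CH2Cl2, 0 °C to rt) should give methyl (Z)-2-[(tert-butoxycarbonyl)amino]-3-(1-Boc-indol-3-yl)acrylate F5. TFA in CH2Cl2 removes both Boc groups. Water then hydrolyses the liberated enamine through its imine tautomer to the keto ester, which comes back to the route at 2.

## Further compounds

F1 | step 4 | methyl 4-(1-Boc-indol-3-yl)-3-(1H-indol-3-yl)-5-[methoxy(methyl)carbamoyl]-1H-pyrrole-2-carboxylate | COC(=O)c1[nH]c(C(=O)N(C)OC)c(-c2cn(C(=O)OC(C)(C)C)c3ccccc23)c1-c1c[nH]c2ccccc12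
F2 | step 3 | methyl (E)-4-(1-Boc-indol-3-yl)-2-oxobut-3-enoate | COC(=O)C(=O)/C=C/c1cn(C(=O)OC(C)(C)C)c2ccccc12
F3 | step 3 | methyl 3,4-dibromo-4-(1-Boc-indol-3-yl)-2-oxobutanoate (racemic, relative configuration of no consequence) | COC(=O)C(=O)C(Br)C(Br)c1cn(C(=O)OC(C)(C)C)c2ccccc12
F4 | step 3 | methyl (Z)-3-bromo-4-(1-Boc-indol-3-yl)-2-oxobut-3-enoate | COC(=O)C(=O)/C(Br)=C/c1cn(C(=O)OC(C)(C)C)c2ccccc12
F5 | step 1 | methyl (Z)-2-[(tert-butoxycarbonyl)amino]-3-(1-Boc-indol-3-yl)acrylate | COC(=O)/C(NC(=O)OC(C)(C)C)=C/c1cn(C(=O)OC(C)(C)C)c2ccccc12
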